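**Remarks on the chemistry (assumptions)**

- The (R)-configured phosphoric acid is assumed to deliver the 2S adduct; if the sense of induction is the opposite, the (S)-catalyst is used and nothing else changes.
- Target, both cycloaddition partners and the cycloadduct were re-derived atom by atom (methide CH2 becomes C4, vinyl CH2 becomes C3, vinyl CH becomes C2, C2 is S in adduct and target); no connectivity or configuration needs correcting.
- Protection is redesigned: benzyl ethers on all spectator phenols and a benzyl carbonate on the 4'-phenol. Methoxymethyl ethers are set aside because an acetal ortho to the ionising carbinol can itself be ionised or transacetalised by the acid, would not survive iodine/DMSO flavone formation, and would need a carcinogenic chloromethyl ether.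

## Structural features

The target is a C–C linked biflavonoid: a (2S)-5,7-dihydroxyflavanone and a 5,7-dihydroxyflavone joined by one biaryl bond between C3' of the flavanone ring B and C3''' of the flavone ring B, each carbon ortho to a phenolic OH, so the core is a 2,2'-biphenol. C2 of ring C is the only stereocentre; it is benzylic, bears the ether oxygen O1, sits β to the C4 ketone and has no stereogenic neighbour, and the biaryl axis with two small ortho groups rotates freely. The fragile points are the β-aryloxy ketone of ring C, which opens to the chalcone by retro-oxa-Michael reaction under base (helped by the 4'-phenoxide) and so racemises, the flavone enone, which is open to strong nucleophiles and over-reduction, and six oxidisable phenols. The difficulty is twofold: C2 must be set absolutely in a ring whose classical closure is reversible, and the two constitutionally alike halves of the biphenol must be told apart. The chosen disconnection reads ring C as a chroman fused to the phloroglucinol ring A: C4, C4a, C8a and O1 are the oxadiene of an o-quinone methide and C3–C2 with its aryl group is a styrene, so C3–C4 and O1–C2 arise in one [4+2] event that also creates C2. The 4'-OH para to C2 is used twice, as the donor that makes the styrene nucleophilic and as the handle by which a chiral phosphoric acid can hold the dienophile. The price is that ring C is formed as a flavan, so the C4 carbonyl is introduced afterwards; the three oxygens of ring A, ortho, ortho and para to C4a, make C4–H the best hydride donor in the molecule.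

## Logic of the disconnections

**18 to 17.** Five aryl O–CH2Ph bonds and the O–C(=O) bond of one benzyl carbonate are cut. All six caps fall in one neutral hydrogenolysis, so the finished flavanone never meets base or strong acid. The forward step must leave the flavone C2=C3 bond, the C4 ketone and the benzylic C2–O1 bond untouched.

**17 to 16 to 15.** The C4=O bond is traced back through the C4 carbinol to C4–H2. This is forced by the cycloaddition, which delivers a flavan. The forward hydride abstraction must choose C4 over C2, which is why the 4'-oxygen of 15 carries an electron-withdrawing carbonate.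

**15 to 14.** The carbonate O–C bond is cut to expose the one free phenol of 14. That phenol is free because the key step needs it, and capping it afterwards costs one step.

**14 to 12 and 3, through 13.** C3–C4 and O1–C2 are cut. This removes ring C and the stereocentre together and divides the molecule into a two-step ring A piece and the biaryl–flavone. The forward step must form only one quinone methide (3 has a single free phenol next to the carbinol), must add with the aryl-bearing carbon on oxygen, and needs catalyst control of the C2 face.

**3 to 2 to 1.** The carbinol is taken back to the aldehyde and two O–benzyl bonds are cut. The chelated ortho hydroxyl of 1 must stay free, since it becomes O1. Because 3 is a labile, electron-rich benzylic alcohol it is made immediately before use.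

**12 to 11.** The vinyl C=C is cut to an aldehyde, so the acid- and polymerisation-prone vinylphenol exists only in the step before the cycloaddition. The olefination must work on a free para-hydroxybenzaldehyde and spare the flavone.

**11 to 9 and 6, through 10.** The central biaryl bond is cut. Joining two different halves avoids the statistical desymmetrisation that a symmetrical biphenol would need, and 6 serves a second time as a building block. The coupling must tolerate a free phenol and make a biaryl with two ortho oxygen substituents.

**9 to 8 to 5 and 7.** The flavone O1–C2 bond and C2=C3 unsaturation are removed to give a 2'-hydroxychalcone, and its Cα=Cβ bond is cut by aldol logic. The oxidative cyclisation must spare the aryl bromide and the benzyl ethers.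

**5 to 4 and 7 to 6.** O–benzyl bonds are cut back to commercial phenols. In 4 the hydrogen-bonded hydroxyl must remain free for the later ring closure.

## Other disconnections considered

**Alternative 1:** The cut is C4–C4a. The (S)-β-aryloxy acid A1 would be converted into a mixed anhydride with trifluoroacetic anhydride and would acylate an ortho carbon of its own 3,5-bis(benzyloxy)phenoxy ring, giving flavanone A2 (intramolecular Friedel–Crafts acylation).
- In its favour: the C4 ketone arrives at the right oxidation level, so the two late oxidations are not needed; here the alternative is better.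
- In its favour: the two ortho positions of the symmetrical ring are equivalent and highly activated, so regiochemistry is as secure as in the chosen plan (equal).
- In its favour: the stereocentre would come from established chemistry (asymmetric reduction of a β-keto ester, then Mitsunobu etherification with inversion); in certainty of stereocontrol the alternative is better.
- Against it: the stereocentre of A1 is a benzylic carbon carrying an aryloxy leaving group and a para-oxygenated aryl ring. The Mitsunobu step risks partial ionisation, and under anhydride/acid A1 can ionise at C2–O1 or eliminate the phenol to a cinnamic acid, so configuration is at risk twice before ring closure.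
- Against it: A2 needs two deprotections, one of them acetate removal on a base-sensitive flavanone, against one in the chosen plan.
- Step economy: the two oxidation steps saved are spent on building the stereocentre with the whole biaryl–flavone attached, so the total is about the same and the linear sequence longer.

**Alternative 2:** The cut is C2–C3. The diazo β-keto ester A3, whose O1–C2 bond comes from simple O-benzylation, would be decomposed by Rh2(PTTL)4, a chiral carboxylate of divalent rhodium, and the carbene would insert into the benzylic ether C–H to give the flavanone-3-carboxylate A4.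
- In its favour: fragment union by Williamson etherification is simpler than anything in the chosen plan, and the ketone is already present; on both points the alternative is better.
- In its favour: ring and stereocentre arise in one catalytic step, in concept the equal of the chosen key step.
- Against it: the insertion must close a six-membered ring while the ether oxygen stands 1,5 to the carbene. Oxonium ylide formation and [1,2]-benzyl shift to a 2-benzylbenzofuranone is the expected competitor, and the enantioselective precedent for this catalyst family concerns five-membered closures.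
- Against it: A4 is a β-aryloxy β-keto ester, so ester cleavage and decarboxylation expose C2 to retro-oxa-Michael epimerisation, and three kinds of protecting group must be handled.
- Comparison: both plans rest on an asymmetric ring closure without direct precedent. The chosen one has no built-in competing pathway of similar weight and leaves a flavan with no acidic α-hydrogen next to C2. Step economy is similar.

**Alternative 3:** The cut is O1–C8a. The (S)-carbinol A5, carrying a bromine on ring A ortho to the propyl chain, would be cyclised with Pd(OAc)2, a bulky di-tert-butylbiarylphosphine and Cs2CO3 (intramolecular Buchwald–Hartwig etherification) to the hexabenzyl flavan A6.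
- In its favour: the coupling is well understood for chromans from bromoaryl alcohols, no bond to the stereocentre is touched, and the carbinol can come from a reliable asymmetric ketone reduction; in certainty of mechanism and stereochemical outcome this alternative is better.
- Against it: the aryl bromide is electron-rich and hindered, and the secondary benzylic alkoxide on divalent palladium can undergo β-hydride elimination to the ketone.
- Against it: A5 needs a chalcone-type assembly, chemoselective saturation beside an aryl bromide and a flavone enone, and the asymmetric reduction, several steps more than the two-step quinone methide precursor.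
- Comparison: A6 is a flavan, so the same two late oxidations follow (equal, no gain). Its 4'-oxygen is a benzyl ether, which leaves C2–H as a para-alkoxybenzyl ether hydrogen and makes the later hydride abstraction less selective than with the acyl-type cap that the free phenol of the chosen cycloadduct allows.

Key step: step 9

## Route

Step 1
Reactants: 1 2,4,6-trihydroxybenzaldehyde
Product: 2 2,4-bis(benzyloxy)-6-hydroxybenzaldehyde
Conditions: BnBr (2.1 equiv), K2CO3, DMF, 0 °C to rt
Reagents that add atoms: benzyl bromide, BrCc1ccccc1
Why: Williamson ether synthesis; the para hydroxyl and one ortho hydroxyl react, while the remaining ortho hydroxyl is locked in a hydrogen bond to the formyl oxygen and is the least nucleophilic.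

Step 2
Reactants: 2 2,4-bis(benzyloxy)-6-hydroxybenzaldehyde
Product: 3 3,5-bis(benzyloxy)-2-(hydroxymethyl)phenol
Conditions: NaBH4, THF/MeOH, 0 °C; neutral work-up; used at once in step 9
Reagents that add atoms: none
Why: Borohydride reduction of an aryl aldehyde; the salicyl alcohol is kept away from acid and heat and is not stored because it ionises easily.

Step 3
Reactants: 4 2',4',6'-trihydroxyacetophenone
Product: 5 1-[2,4-bis(benzyloxy)-6-hydroxyphenyl]ethan-1-one
Conditions: BnBr (2.1 equiv), K2CO3, DMF, rt
Reagents that add atoms: benzyl bromide, BrCc1ccccc1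
Why: Williamson ether synthesis with the same chelation-based selectivity as in step 1; the hydroxyl bonded to the acetyl oxygen stays free for the later pyranone closure.

Step 4
Reactants: 6 3-bromo-4-hydroxybenzaldehyde
Product: 7 4-(benzyloxy)-3-bromobenzaldehyde
Conditions: BnBr, K2CO3, DMF, rt
Reagents that add atoms: benzyl bromide, BrCc1ccccc1
Why: Williamson ether synthesis on a single acidic phenol; nothing else in the molecule reacts.

Step 5
Reactants: 5 1-[2,4-bis(benzyloxy)-6-hydroxyphenyl]ethan-1-one and 7 4-(benzyloxy)-3-bromobenzaldehyde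
Product: 8 (E)-1-[2,4-bis(benzyloxy)-6-hydroxyphenyl]-3-[4-(benzyloxy)-3-bromophenyl]prop-2-en-1-one
Conditions: KOH (aq), EtOH/THF, rt
Reagents that add atoms: none
Why: Claisen–Schmidt aldol condensation of a methyl ketone with a non-enolisable aldehyde; dehydration gives the conjugated E-chalcone, and any flavanone formed by ring closure is converted in step 6 as well.

Step 6
Reactants: 8 (E)-1-[2,4-bis(benzyloxy)-6-hydroxyphenyl]-3-[4-(benzyloxy)-3-bromophenyl]prop-2-en-1-one
Product: 9 5,7-bis(benzyloxy)-2-[4-(benzyloxy)-3-bromophenyl]-4H-chromen-4-one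
Conditions: I2 (10 mol%), DMSO, 130 °C
Reagents that add atoms: none
Why: Iodine-catalysed oxidative cyclisation of a 2'-hydroxychalcone (oxa-Michael closure, α-iodination, loss of HI, with DMSO reoxidising HI to I2); aryl bromide and benzyl ethers are expected to survive.

Step 7
Reactants: 9 5,7-bis(benzyloxy)-2-[4-(benzyloxy)-3-bromophenyl]-4H-chromen-4-one and 6 3-bromo-4-hydroxybenzaldehyde
Product: 11 3-{2-(benzyloxy)-5-[5,7-bis(benzyloxy)-4-oxo-4H-chromen-2-yl]phenyl}-4-hydroxybenzaldehyde, via flavone pinacol boronate 10 (not isolated)
Conditions: B2pin2 (1.05 equiv), PdCl2(dppf), KOAc, 1,4-dioxane, 90 °C; then 6, aq K3PO4, 90 °C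
Reagents that add atoms: bis(pinacolato)diboron, CC1(C)OB(OC1(C)C)B1OC(C)(C)C(C)(C)O1 (its boryl group is carried by intermediate 10 only and no atom of it remains in 11)
Why: Miyaura borylation followed in the same flask by Suzuki–Miyaura cross-coupling; the C–Br bond of 6 is activated by the para formyl group, the free phenol is tolerated as its phenoxide, and the near-stoichiometric diboron leaves none to borylate 6.

Step 8
Reactants: 11 3-{2-(benzyloxy)-5-[5,7-bis(benzyloxy)-4-oxo-4H-chromen-2-yl]phenyl}-4-hydroxybenzaldehyde
Product: 12 5,7-bis(benzyloxy)-2-[4-(benzyloxy)-3-(2-hydroxy-5-vinylphenyl)phenyl]-4H-chromen-4-one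
Conditions: Ph3PCH3Br (3.5 equiv), KOtBu, THF, 0 °C to rt; BHT on work-up; used at once
Reagents that add atoms: methyltriphenylphosphonium bromide, [Br-].C[P+](c1ccccc1)(c1ccccc1)c1ccccc1
Why: Wittig methylenation; excess ylide is used because one equivalent deprotonates the phenol, and the pyranone carbonyl, a vinylogous ester, should not olefinate at this temperature.

Step 9
Reactants: 12 5,7-bis(benzyloxy)-2-[4-(benzyloxy)-3-(2-hydroxy-5-vinylphenyl)phenyl]-4H-chromen-4-one and 3 3,5-bis(benzyloxy)-2-(hydroxymethyl)phenol
Product: 14 5,7-bis(benzyloxy)-2-{4-(benzyloxy)-3-[5-((2S)-5,7-bis(benzyloxy)chroman-2-yl)-2-hydroxyphenyl]phenyl}-4H-chromen-4-one, via o-quinone methide 13 (not isolated)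
Conditions: (R)-TRIP [(R)-3,3'-bis(2,4,6-triisopropylphenyl)-1,1'-binaphthyl-2,2'-diyl hydrogen phosphate] (10 mol%), 4 Å MS, PhMe/CH2Cl2 (4:1), 0 °C; 3 (1.5 equiv) added slowly
Reagents that add atoms: none
Why: Proposed new method: the phosphoric acid protonates the benzylic hydroxyl of 3, and loss of water, assisted by the ortho phenol and the two benzyloxy donors, gives o-quinone methide 13 hydrogen-bonded to the phosphate; the terminal vinyl carbon of 12, made nucleophilic by the para hydroxyl, attacks the methide carbon (C3–C4), and the resulting para-quinone methide or benzylic cation is captured by the ring A oxygen (O1–C2), an inverse-electron-demand hetero-Diels–Alder reaction that may be concerted and asynchronous or stepwise. The closest known reaction types are the acid-promoted [4+2] of o-quinone methides with styrenes to racemic flavans and the chiral-phosphoric-acid [4+2] of o-quinone methides from o-hydroxybenzyl alcohols with hydroxystyrenes; what is new is a methide with an unsubstituted terminus, so that the only stereocentre is created in the C–O bond-forming event. Ring C closes as the six-membered adduct of a 4π oxadiene and a 2π alkene or, in the stepwise limit, by 6-exo-trig oxa-1,6-addition of the ring A phenol to the para-quinone methide. C2 is controlled by the catalyst: the phosphate is expected to bridge the 4'-oxygen of the dienophile and the ring A hydroxyl, so that the binaphthyl pocket exposes one face of C2, taken here to lead to S. Regiochemistry follows polarity matching (nucleophilic CH2 to the methide carbon, aryl-bearing carbon to oxygen), and 3 can form only one quinone methide because its other two oxygens are benzylated. Chemoselectivity against self-condensation of 13 with the electron-rich ring of 3 is sought by keeping 3 dilute through slow addition to 12 and catalyst. The benzyl ethers and the flavone are inert to the acid, and the adduct is capped in step 10 without delay because its C2–O1 bond is a para-hydroxybenzyl ether that could ionise reversibly.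

Step 10
Reactants: 14 5,7-bis(benzyloxy)-2-{4-(benzyloxy)-3-[5-((2S)-5,7-bis(benzyloxy)chroman-2-yl)-2-hydroxyphenyl]phenyl}-4H-chromen-4-one
Product: 15 benzyl 4-[(2S)-5,7-bis(benzyloxy)chroman-2-yl]-2-{2-(benzyloxy)-5-[5,7-bis(benzyloxy)-4-oxo-4H-chromen-2-yl]phenyl}phenyl carbonate
Conditions: CbzCl, Et3N, DMAP (cat.), CH2Cl2, 0 °C
Reagents that add atoms: benzyl chloroformate, O=C(Cl)OCc1ccccc1
Why: O-acylation of the only free phenol; the carbonate withdraws electron density from ring B, which lowers the hydride-donor ability of C2–H and shuts off ionisation of C2–O1, and it leaves with the benzyl ethers in step 13.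

Step 11
Reactants: 15 benzyl 4-[(2S)-5,7-bis(benzyloxy)chroman-2-yl]-2-{2-(benzyloxy)-5-[5,7-bis(benzyloxy)-4-oxo-4H-chromen-2-yl]phenyl}phenyl carbonate
Product: 16 benzyl 4-[(2S,4RS)-5,7-bis(benzyloxy)-4-hydroxychroman-2-yl]-2-{2-(benzyloxy)-5-[5,7-bis(benzyloxy)-4-oxo-4H-chromen-2-yl]phenyl}phenyl carbonate (mixture of C4 epimers)
Conditions: DDQ (1.3 equiv), CH2Cl2/pH 7 buffer (10:1), 0 °C
Reagents that add atoms: water, O
Why: DDQ benzylic oxidation by hydride abstraction at C4, whose cation is stabilised by the three oxygens of ring A, followed by capture with water; the new C4 centre is unselective and irrelevant because step 12 removes it, and C2 and the benzyl CH2 groups on unactivated phenyl rings are much poorer hydride donors.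

Step 12
Reactants: 16 benzyl 4-[(2S,4RS)-5,7-bis(benzyloxy)-4-hydroxychroman-2-yl]-2-{2-(benzyloxy)-5-[5,7-bis(benzyloxy)-4-oxo-4H-chromen-2-yl]phenyl}phenyl carbonate
Product: 17 benzyl 4-[(2S)-5,7-bis(benzyloxy)-4-oxochroman-2-yl]-2-{2-(benzyloxy)-5-[5,7-bis(benzyloxy)-4-oxo-4H-chromen-2-yl]phenyl}phenyl carbonate
Conditions: Dess–Martin periodinane, NaHCO3, CH2Cl2, 0 °C to rt
Reagents that add atoms: none
Why: Dess–Martin oxidation of a secondary benzylic alcohol under buffered, essentially neutral conditions, so the alcohol does not ionise and the new β-aryloxy ketone never meets base; C2 is untouched.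

Step 13
Reactants: 17 benzyl 4-[(2S)-5,7-bis(benzyloxy)-4-oxochroman-2-yl]-2-{2-(benzyloxy)-5-[5,7-bis(benzyloxy)-4-oxo-4H-chromen-2-yl]phenyl}phenyl carbonate
Product: 18 (2S)-2-{3-[5-(5,7-dihydroxy-4-oxo-4H-chromen-2-yl)-2-hydroxyphenyl]-4-hydroxyphenyl}-5,7-dihydroxychroman-4-one
Conditions: H2 (1 atm), 10% Pd/C, EtOAc/MeOH, rt
Reagents that add atoms: none
Why: Catalytic hydrogenolysis of five aryl benzyl ethers and of the benzyl carbonate, whose carbonic acid loses CO2; the neutral medium preserves C2, and flavone enone and aryl ketone are not expected to be reduced at one atmosphere.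

## Compound list

1 | 2,4,6-trihydroxybenzaldehyde | O=Cc1c(O)cc(O)cc1O | starting material
2 | 2,4-bis(benzyloxy)-6-hydroxybenzaldehyde | O=Cc1c(O)cc(OCc2ccccc2)cc1OCc1ccccc1 | intermediate
3 | 3,5-bis(benzyloxy)-2-(hydroxymethyl)phenol | OCc1c(O)cc(OCc2ccccc2)cc1OCc1ccccc1 | intermediate
4 | 2',4',6'-trihydroxyacetophenone | CC(=O)c1c(O)cc(O)cc1O | starting material
5 | 1-[2,4-bis(benzyloxy)-6-hydroxyphenyl]ethan-1-one | CC(=O)c1c(O)cc(OCc2ccccc2)cc1OCc1ccccc1 | intermediate
6 | 3-bromo-4-hydroxybenzaldehyde | O=Cc1ccc(O)c(Br)c1 | starting material
7 | 4-(benzyloxy)-3-bromobenzaldehyde | O=Cc1ccc(OCc2ccccc2)c(Br)c1 | intermediate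
8 | (E)-1-[2,4-bis(benzyloxy)-6-hydroxyphenyl]-3-[4-(benzyloxy)-3-bromophenyl]prop-2-en-1-one | O=C(/C=C/c1ccc(OCc2ccccc2)c(Br)c1)c1c(O)cc(OCc2ccccc2)cc1OCc1ccccc1 | intermediate
9 | 5,7-bis(benzyloxy)-2-[4-(benzyloxy)-3-bromophenyl]-4H-chromen-4-one | O=c1cc(-c2ccc(OCc3ccccc3)c(Br)c2)oc2cc(OCc3ccccc3)cc(OCc3ccccc3)c12 | intermediate
10 | 5,7-bis(benzyloxy)-2-[4-(benzyloxy)-3-(4,4,5,5-tetramethyl-1,3,2-dioxaborolan-2-yl)phenyl]-4H-chromen-4-one | O=c1cc(-c2ccc(OCc3ccccc3)c(B3OC(C)(C)C(C)(C)O3)c2)oc2cc(OCc3ccccc3)cc(OCc3ccccc3)c12 | intermediate (not isolated)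
11 | 3-{2-(benzyloxy)-5-[5,7-bis(benzyloxy)-4-oxo-4H-chromen-2-yl]phenyl}-4-hydroxybenzaldehyde | O=Cc1ccc(O)c(-c2cc(-c3cc(=O)c4c(OCc5ccccc5)cc(OCc5ccccc5)cc4o3)ccc2OCc2ccccc2)c1 | intermediate
12 | 5,7-bis(benzyloxy)-2-[4-(benzyloxy)-3-(2-hydroxy-5-vinylphenyl)phenyl]-4H-chromen-4-one | C=Cc1ccc(O)c(-c2cc(-c3cc(=O)c4c(OCc5ccccc5)cc(OCc5ccccc5)cc4o3)ccc2OCc2ccccc2)c1 | intermediate
13 | 3,5-bis(benzyloxy)-6-methylidenecyclohexa-2,4-dien-1-one | C=C1C(=O)C=C(OCc2ccccc2)C=C1OCc1ccccc1 | intermediate (not isolated)
14 | 5,7-bis(benzyloxy)-2-{4-(benzyloxy)-3-[5-((2S)-5,7-bis(benzyloxy)chroman-2-yl)-2-hydroxyphenyl]phenyl}-4H-chromen-4-one | C1C[C@@H](c2ccc(O)c(-c3cc(-c4cc(=O)c5c(OCc6ccccc6)cc(OCc6ccccc6)cc5o4)ccc3OCc3ccccc3)c2)Oc2cc(OCc3ccccc3)cc(OCc3ccccc3)c21 | intermediate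
15 | benzyl 4-[(2S)-5,7-bis(benzyloxy)chroman-2-yl]-2-{2-(benzyloxy)-5-[5,7-bis(benzyloxy)-4-oxo-4H-chromen-2-yl]phenyl}phenyl carbonate | C1C[C@@H](c2ccc(OC(=O)OCc7ccccc7)c(-c3cc(-c4cc(=O)c5c(OCc6ccccc6)cc(OCc6ccccc6)cc5o4)ccc3OCc3ccccc3)c2)Oc2cc(OCc3ccccc3)cc(OCc3ccccc3)c21 | intermediate
16 | benzyl 4-[(2S,4RS)-5,7-bis(benzyloxy)-4-hydroxychroman-2-yl]-2-{2-(benzyloxy)-5-[5,7-bis(benzyloxy)-4-oxo-4H-chromen-2-yl]phenyl}phenyl carbonate | OC1C[C@@H](c2ccc(OC(=O)OCc7ccccc7)c(-c3cc(-c4cc(=O)c5c(OCc6ccccc6)cc(OCc6ccccc6)cc5o4)ccc3OCc3ccccc3)c2)Oc2cc(OCc3ccccc3)cc(OCc3ccccc3)c21 | intermediate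
17 | benzyl 4-[(2S)-5,7-bis(benzyloxy)-4-oxochroman-2-yl]-2-{2-(benzyloxy)-5-[5,7-bis(benzyloxy)-4-oxo-4H-chromen-2-yl]phenyl}phenyl carbonate | O=C1C[C@@H](c2ccc(OC(=O)OCc7ccccc7)c(-c3cc(-c4cc(=O)c5c(OCc6ccccc6)cc(OCc6ccccc6)cc5o4)ccc3OCc3ccccc3)c2)Oc2cc(OCc3ccccc3)cc(OCc3ccccc3)c21 | intermediate
18 | (2S)-2-{3-[5-(5,7-dihydroxy-4-oxo-4H-chromen-2-yl)-2-hydroxyphenyl]-4-hydroxyphenyl}-5,7-dihydroxychroman-4-one | O=C1C[C@@H](c2ccc(O)c(-c3cc(-c4cc(=O)c5c(O)cc(O)cc5o4)ccc3O)c2)Oc2cc(O)cc(O)c21 | target

## Step count and least certain steps

Total: 13 steps. Longest linear sequence: 10 steps (steps 4, 5, 6, 7, 8, 9, 10, 11, 12, 13 from compound 6, or equally steps 3, 5 to 13 from compound 4).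

**Step 9 (key step).**
- What may go wrong: poor facial selectivity in the C2–O1 closure, because the catalyst must differentiate the faces of a para-quinone methide remote from its binding site; a racemic background pathway; self-condensation of the quinone methide with the electron-rich ring of its precursor; acid-induced oligomerisation of the vinylphenol; and erosion of enantiopurity by reversible ionisation of the C2–O1 bond of the adduct.
- Fallback (known chemistry, sets out from 12 and 3, returns at 14): the two partners are combined under an achiral Brønsted acid such as diphenyl phosphate, the established acid-promoted o-quinone methide/styrene cycloaddition, to give racemic 5,7-bis(benzyloxy)-2-{4-(benzyloxy)-3-[5-(5,7-bis(benzyloxy)chroman-2-yl)-2-hydroxyphenyl]phenyl}-4H-chromen-4-one F1. This is resolved by preparative chromatography on a chiral stationary phase; the 2S half is 14, which re-enters at step 10, and the mirror-image half is set aside.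

**Step 11.**
- What may go wrong: over-oxidation, by loss of a C3 proton from the C4 cation to a flav-3-ene and a second hydride loss to a flavylium ion, which would erase C2; and competing hydride abstraction at C2.
- Fallback (sets out from 15, returns at 16): classical benzylic acetoxylation of the flavan with Pb(OAc)4 in benzene, in which the acetate is delivered from lead and no long-lived free cation sits beside an excess of oxidant. This gives benzyl 4-[(2S,4RS)-4-acetoxy-5,7-bis(benzyloxy)chroman-2-yl]-2-{2-(benzyloxy)-5-[5,7-bis(benzyloxy)-4-oxo-4H-chromen-2-yl]phenyl}phenyl carbonate F2. Its very labile benzylic acetate is solvolysed in NaHCO3-buffered aqueous acetone to 16.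

**Step 7.**
- What may go wrong: protodeboronation of the ortho-alkoxy boronate, homocoupling, borylation of the second bromide by residual diboron, and slow oxidative addition to the bromophenoxide.
- Fallback (sets out from 9, returns at 12, bypassing 10, 11 and step 8): Suzuki–Miyaura coupling of 9 with commercial (5-chloro-2-hydroxyphenyl)boronic acid (PdCl2(dppf), K2CO3, dioxane/water), in which the C–Cl bond is inert, gives 5,7-bis(benzyloxy)-2-[4-(benzyloxy)-3-(5-chloro-2-hydroxyphenyl)phenyl]-4H-chromen-4-one F4. Suzuki–Miyaura vinylation of the aryl chloride with potassium vinyltrifluoroborate (Pd(OAc)2, XPhos, K2CO3, THF/water) then gives 12.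

**Step 8.**
- What may go wrong: incomplete olefination because the phenoxide deactivates the aldehyde, attack of ylide or alkoxide on the pyranone, and polymerisation of the vinylphenol during isolation.
- Fallback (sets out from 11, returns at 12): Knoevenagel–Doebner condensation with malonic acid (pyridine, catalytic piperidine) gives (E)-3-{3-[2-(benzyloxy)-5-(5,7-bis(benzyloxy)-4-oxo-4H-chromen-2-yl)phenyl]-4-hydroxyphenyl}prop-2-enoic acid F3. Its base-mediated decarboxylation (Et3N, DMF, about 110 °C, BHT), which para-hydroxycinnamic acids undergo through their quinone methide tautomer, gives 12.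

**Step 1.**
- What may go wrong: imperfect discrimination between the three hydroxyls (over-alkylation) and competing C-benzylation of the phloroglucinol ring.
- Fallback (sets out from 1, returns at 2): exhaustive O-benzylation (BnBr, K2CO3, DMF, 60 °C) gives 2,4,6-tris(benzyloxy)benzaldehyde F5. Chelation-directed removal of one benzyl group ortho to the formyl group with MgBr2·OEt2 (toluene/Et2O, warm) gives 2.

**Step 13.**
- What may go wrong: over-reduction, namely saturation of the flavone C2=C3 bond or hydrogenolytic opening of the benzylic C2–O1 bond to a dihydrochalcone.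
- Fallback (sets out from 17, returns at 18, no new compound): Lewis-acid debenzylation with BCl3 and pentamethylbenzene as cation scavenger in CH2Cl2 at −78 °C. This removes the five benzyl ethers and the benzyl group of the carbonate without hydrogen and leaves the free phenol after loss of CO2 on work-up.

## Further compounds

F1 | step 9 | racemic 5,7-bis(benzyloxy)-2-{4-(benzyloxy)-3-[5-(5,7-bis(benzyloxy)chroman-2-yl)-2-hydroxyphenyl]phenyl}-4H-chromen-4-one | C1CC(c2ccc(O)c(-c3cc(-c4cc(=O)c5c(OCc6ccccc6)cc(OCc6ccccc6)cc5o4)ccc3OCc3ccccc3)c2)Oc2cc(OCc3ccccc3)cc(OCc3ccccc3)c21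
F2 | step 11 | benzyl 4-[(2S,4RS)-4-acetoxy-5,7-bis(benzyloxy)chroman-2-yl]-2-{2-(benzyloxy)-5-[5,7-bis(benzyloxy)-4-oxo-4H-chromen-2-yl]phenyl}phenyl carbonate | CC(=O)OC1C[C@@H](c2ccc(OC(=O)OCc7ccccc7)c(-c3cc(-c4cc(=O)c5c(OCc6ccccc6)cc(OCc6ccccc6)cc5o4)ccc3OCc3ccccc3)c2)Oc2cc(OCc3ccccc3)cc(OCc3ccccc3)c21
F3 | step 8 | (E)-3-{3-[2-(benzyloxy)-5-(5,7-bis(benzyloxy)-4-oxo-4H-chromen-2-yl)phenyl]-4-hydroxyphenyl}prop-2-enoic acid | OC(=O)/C=C/c1ccc(O)c(-c2cc(-c3cc(=O)c4c(OCc5ccccc5)cc(OCc5ccccc5)cc4o3)ccc2OCc2ccccc2)c1
F4 | step 7 | 5,7-bis(benzyloxy)-2-[4-(benzyloxy)-3-(5-chloro-2-hydroxyphenyl)phenyl]-4H-chromen-4-one | Clc1ccc(O)c(-c2cc(-c3cc(=O)c4c(OCc5ccccc5)cc(OCc5ccccc5)cc4o3)ccc2OCc2ccccc2)c1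
F5 | step 1 | 2,4,6-tris(benzyloxy)benzaldehyde | O=Cc1c(OCc2ccccc2)cc(OCc2ccccc2)cc1OCc1ccccc1
F0 | step 13 | none | none
A1 | alternative 1 | (3S)-3-{4-acetoxy-3-[2-acetoxy-5-(5,7-bis(benzyloxy)-4-oxo-4H-chromen-2-yl)phenyl]phenyl}-3-[3,5-bis(benzyloxy)phenoxy]propanoic acid | OC(=O)C[C@@H](c1ccc(OC(C)=O)c(-c2cc(-c3cc(=O)c4c(OCc5ccccc5)cc(OCc5ccccc5)cc4o3)ccc2OC(C)=O)c1)Oc1cc(OCc2ccccc2)cc(OCc2ccccc2)c1
A2 | alternative 1 | (2S)-flavanone–flavone tetrabenzyl ether diacetate | O=C1C[C@@H](c2ccc(OC(C)=O)c(-c3cc(-c4cc(=O)c5c(OCc6ccccc6)cc(OCc6ccccc6)cc5o4)ccc3OC(C)=O)c2)Oc2cc(OCc3ccccc3)cc(OCc3ccccc3)c21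
A3 | alternative 2 | tert-butyl 2-diazo-3-oxo-3-[2-(arylmethoxy)-4,6-bis(tert-butyldimethylsilyloxy)phenyl]propanoate, aryl being the tris(methoxymethyl)-protected biaryl–flavone | CC(C)(C)OC(=O)C(=[N+]=[N-])C(=O)c1c(OCc2ccc(OCOC)c(-c3cc(-c4cc(=O)c5c(OCOC)cc(OCOC)cc5o4)ccc3OCOC)c2)cc(O[Si](C)(C)C(C)(C)C)cc1O[Si](C)(C)C(C)(C)C
A4 | alternative 2 | tert-butyl (2S)-flavanone-3-carboxylate, C3 undefined | O=C1C(C(=O)OC(C)(C)C)[C@@H](c2ccc(OCOC)c(-c3cc(-c4cc(=O)c5c(OCOC)cc(OCOC)cc5o4)ccc3OCOC)c2)Oc2cc(O[Si](C)(C)C(C)(C)C)cc(O[Si](C)(C)C(C)(C)C)c21
A5 | alternative 3 | (1S)-3-[2-bromo-4,6-bis(benzyloxy)phenyl]-1-{4-(benzyloxy)-3-[2-(benzyloxy)-5-(5,7-bis(benzyloxy)-4-oxo-4H-chromen-2-yl)phenyl]phenyl}propan-1-ol | Brc1cc(OCc2ccccc2)cc(OCc2ccccc2)c1CC[C@@H](c1ccc(OCc2ccccc2)c(-c2cc(-c3cc(=O)c4c(OCc5ccccc5)cc(OCc5ccccc5)cc4o3)ccc2OCc2ccccc2)c1)O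
A6 | alternative 3 | (2S)-flavan–flavone hexabenzyl ether | C1C[C@@H](c2ccc(OCc3ccccc3)c(-c3cc(-c4cc(=O)c5c(OCc6ccccc6)cc(OCc6ccccc6)cc5o4)ccc3OCc3ccccc3)c2)Oc2cc(OCc3ccccc3)cc(OCc3ccccc3)c21
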